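(The runs come from a simulation for an exercise; noise was put on by code.)

Start with the easy step: a starting complex gives up one leaving ligand and takes one incoming ligand, so one [incoming ligand] goes for each [starting complex] lost.

in all of them: starting complex 0.32 M

| run | incoming ligand | leaving ligand | remark | time |
|---|---|---|---|---|
| ash | 0.29 M | 0.16 M | run made earlier |  |
| larch | 0.77 M | 0.16 M | run made earlier |  |
| blue | 0.384 M | 0.160 M |  | 15 h |
| grey | 0.480 M | 0.160 M |  | 15 h |
| ochre | 0.960 M | 0.160 M |  | 15 h |

| run | time / h | complex with one exchanged / % | complex with two exchanged / % |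
|---|---|---|---|
| ash | 0.833 | 2.9 | 0 |
| ash | 2.00 | 8.6 | 0 |
| ash | 5.00 | 19.2 | 0.6 |
| ash | 10.0 | 29.9 | 0.9 |
| larch | 2.50 | 24.5 | 1.0 |
| larch | 5.00 | 41.2 | 1.0 |
| larch | 8.00 | 56.2 | 2.1 |
| larch | 10.0 | 60.7 | 2.5 |

(scatter of a reading: 1 percentage point)

* how much complex with one exchanged is there at the end, in percent of the starting complex charged: for each flask in turn (blue, grey, ochre)

- what was read earlier has a scatter of 1 percentage point, one standard deviation

Ina calls the flask pseudo-first-order: [incoming ligand] stays at its charge, and [starting complex] decays as exp(−k[incoming ligand]t). Per calls it second order: the difference [incoming ligand] − [starting complex] stays at its charged margin, and the ratio [starting complex]/[incoming ligand] decays from its charged value as exp(−k·margin·t).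

Ina's law, read on the ash run, gives 0.155 M⁻¹ h⁻¹ at 2.00 h but 0.127 M⁻¹ h⁻¹ at 10.0 h, a constant that ends lower than it began. Per's law, read at 10.0 h, gives 0.157 M⁻¹ h⁻¹ on ash and 0.154 M⁻¹ h⁻¹ on larch. He carries their mean, 0.156 M⁻¹ h⁻¹, the exchange constant: the rate of loss of starting complex per [starting complex] per [incoming ligand].

In blue, one exchange on each starting complex takes 83.3% of the incoming ligand charged, more than the 33.3% it takes in ochre. For starting complex left at 15 h in blue, grey and ochre, Ina, with her early constant, says 40.9%, 32.7% and 10.7%. Per says 50.8%, 42.4% and 16.1%. I side with Per, and so expect complex with one exchanged to stand under 49.2%, 57.6% and 83.9%, the starting complex lost; larch at 10.0 h shows 2.5% of complex with two exchanged beside 60.7% of complex with one exchanged.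

The forecast, reckoned “with the ligand depleted as it is consumed”, says 47%, 55% and 75%. The flasks give 47.5%, 54.8% and 73.5%, with starting complex left at 50%, 42% and 16%, against Per's 50.8%, 42.4% and 16.1%. Ina's law comes nearest in ochre, which keeps more of its incoming ligand than blue: she is 5.5 percentage points off there against 9.5 points in blue.

    complex with two exchanged + incoming ligand → over-reaction product (k = 0.230 M⁻¹ h⁻¹)
    complex with two exchanged + incoming ligand → leaving ligand + complex with three exchanged (k = 0.120 M⁻¹ h⁻¹)
    complex with one exchanged + incoming ligand → leaving ligand + complex with two exchanged (k = 0.0180 M⁻¹ h⁻¹)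
    starting complex + incoming ligand → leaving ligand + complex with one exchanged (k = 0.160 M⁻¹ h⁻¹)

In blue at 15.0 h, with 56% of the incoming ligand left, the exchange constant gives starting complex a half-life of 20.6 h, while complex with one exchanged has 180 h by its onward step. Blue then makes complex with one exchanged 9.46 times faster than it uses it up. In ochre at 15.0 h, with 66% of the incoming ligand left, the same constant gives starting complex a half-life of 6.98 h.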